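**Assumption:** the target is the (3R)-isoflavanone with a (2E)-geranyl chain, as the SMILES encodes; a sequence run in one flask is counted as one step.

## Retrosynthetic overview

1. Target 14 ⇒ isoflavone 13: the two hydrogens at C2/C3 are added last by a reductase-type (NADH-mimic) asymmetric transfer hydrogenation, which sets the only stereocentre.
2. 13 ⇒ bromo-isoflavone 7: the C5'–geranyl bond comes from an aryl stannane and (E)-geranyl bromide, after the methyl ethers have been exchanged for acetates.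
3. 7 ⇒ flavanone 6 by an isoflavone-synthase-type oxidative 2,3-aryl shift; 6 ⇒ chalcone 5 (oxa-Michael closure of ring C) ⇒ acetophenone 3 + aldehyde 4 (Claisen–Schmidt).
4. 3 ⇒ C2-symmetric phenol 2 ⇒ aldehyde 1: the symmetry makes the acylation, and therefore the 6-methyl (not 8-methyl) pattern, unambiguous.
5. Ring order: rings A and B are bought; ring C is closed in step 3 and rearranged in step 4; the stereocentre is set in step 9.

## Route

**Step 1**
Reactants: 1 4-hydroxy-2,6-dimethoxybenzaldehyde
Product: 2 3,5-dimethoxy-4-methylphenol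
Conditions: H2 (4 bar), 10% Pd/C, AcOH, 50 °C
Reagents that add atoms: none
Why: Catalytic hydrogenation reduces the aldehyde, and the benzylic C–O bond, activated by the para-OH and two ortho-OMe groups, is then hydrogenolysed to CH3, giving a phenol whose two free ring positions are equivalent.

**Step 2**
Reactants: 2 3,5-dimethoxy-4-methylphenol
Product: 3 1-(6-hydroxy-2,4-dimethoxy-3-methylphenyl)ethan-1-one
Conditions: Ac2O, BF3·OEt2, 70 °C; then H2O, 60 °C
Reagents that add atoms: acetic anhydride, CC(=O)OC(C)=O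
Why: BF3-mediated Friedel–Crafts (Fries-type) C-acetylation can only occur at the two equivalent positions ortho to the OH, so the free OH sits next to ring H and the OMe next to the C-methyl, and the BF2 chelate of the product stops a second acylation.

**Step 3**
Reactants: 3 1-(6-hydroxy-2,4-dimethoxy-3-methylphenyl)ethan-1-one; 4 5-bromo-2,4-dimethoxybenzaldehyde
Product: 6 (±)-2-(5-bromo-2,4-dimethoxyphenyl)-5,7-dimethoxy-6-methylchroman-4-one, via 2'-hydroxychalcone 5 (not isolated)
Conditions: KOH, EtOH–H2O, rt; then AcOH, reflux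
Reagents that add atoms: none
Why: Claisen–Schmidt aldol condensation gives the E-chalcone, and the acetate-buffered reflux closes ring C by intramolecular oxa-Michael addition of the only free phenol (the chalcone-isomerase step, favoured by the 6'-methoxy group); C2 forms racemic and is erased in step 4.

**Step 4**
Reactants: 6 (±)-2-(5-bromo-2,4-dimethoxyphenyl)-5,7-dimethoxy-6-methylchroman-4-one
Product: 7 3-(5-bromo-2,4-dimethoxyphenyl)-5,7-dimethoxy-6-methyl-4H-chromen-4-one
Conditions: PhI(OH)OTs (Koser's reagent), MeCN, reflux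
Reagents that add atoms: none
Why: Hypervalent-iodine oxidative 2,3-aryl migration of a flavanone (the chemical counterpart of isoflavone synthase): the enol attacks I(III) at C3, the electron-rich 2,4-dimethoxyaryl group shifts from C2 to C3 as PhI leaves, and the O-stabilised C2 cation loses H-3 to give the isoflavone.

**Step 5**
Reactants: 7 3-(5-bromo-2,4-dimethoxyphenyl)-5,7-dimethoxy-6-methyl-4H-chromen-4-one
Product: 9 3-(2,4-diacetoxy-5-bromophenyl)-6-methyl-4-oxo-4H-chromene-5,7-diyl diacetate, via tetrahydroxy bromoisoflavone 8 (not isolated)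
Conditions: BBr3, CH2Cl2, −78 °C → rt; MeOH, evaporate; then Ac2O, pyridine, DMAP, rt
Reagents that add atoms: acetic anhydride, CC(=O)OC(C)=O
Why: BBr3 ether cleavage removes all four methyl groups while the isoflavone core and the aryl bromide are inert, and O-acetylation of the crude tetraphenol gives a chromatographable tetraacetate whose masked phenols cannot be O-allylated or protonate the organometallics of steps 6 and 7.

**Step 6**
Reactants: 9 3-(2,4-diacetoxy-5-bromophenyl)-6-methyl-4-oxo-4H-chromene-5,7-diyl diacetate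
Product: 10 3-[2,4-diacetoxy-5-(tributylstannyl)phenyl]-6-methyl-4-oxo-4H-chromene-5,7-diyl diacetate
Conditions: (Bu3Sn)2, Pd(PPh3)4 (cat.), PhMe, 110 °C
Reagents that add atoms: hexabutylditin, CCCC[Sn](CCCC)(CCCC)[Sn](CCCC)(CCCC)CCCC
Why: Pd(0)-catalysed stannylation of the single aryl bromide (oxidative addition, Sn–Sn transmetalation, reductive elimination) is neutral, leaves acetates and chromone untouched, and makes C5' the nucleophile so that the geranyl unit can enter as the electrophile.

**Step 7**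
Reactants: 10 3-[2,4-diacetoxy-5-(tributylstannyl)phenyl]-6-methyl-4-oxo-4H-chromene-5,7-diyl diacetate; 11 geranyl bromide, (2E)-1-bromo-3,7-dimethylocta-2,6-diene
Product: 12 3-{2,4-diacetoxy-5-[(2E)-3,7-dimethylocta-2,6-dien-1-yl]phenyl}-6-methyl-4-oxo-4H-chromene-5,7-diyl diacetate
Conditions: Pd2(dba)3 (cat.), AsPh3, THF, 60 °C
Reagents that add atoms: none
Why: Stille coupling with the allylic bromide as electrophile: the η3-geranyl-palladium complex keeps the E geometry (syn/anti exchange would need a tertiary σ-allyl), and the aryl group is delivered to the unhindered primary terminus, giving the linear E-geranyl arene at C5' only.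

**Step 8**
Reactants: 12 3-{2,4-diacetoxy-5-[(2E)-3,7-dimethylocta-2,6-dien-1-yl]phenyl}-6-methyl-4-oxo-4H-chromene-5,7-diyl diacetate
Product: 13 3-{5-[(2E)-3,7-dimethylocta-2,6-dien-1-yl]-2,4-dihydroxyphenyl}-5,7-dihydroxy-6-methyl-4H-chromen-4-one
Conditions: K2CO3 (cat.), MeOH, 0 °C → rt; then AcOH
Reagents that add atoms: none
Why: Base-catalysed transesterification (Zemplén-type methanolysis) cleaves the four aryl acetates under conditions that neither open the phenoxide-deactivated chromone nor touch the geranyl chain.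

**Step 9**
Reactants: 13 3-{5-[(2E)-3,7-dimethylocta-2,6-dien-1-yl]-2,4-dihydroxyphenyl}-5,7-dihydroxy-6-methyl-4H-chromen-4-one
Product: 14 (3R)-3-{5-[(2E)-3,7-dimethylocta-2,6-dien-1-yl]-2,4-dihydroxyphenyl}-5,7-dihydroxy-6-methylchroman-4-one
Conditions: TRIP (10 mol %) of the enantiomeric series that gives (3R)-14, Hantzsch ester (diethyl 1,4-dihydro-2,6-dimethylpyridine-3,5-dicarboxylate), 1,4-dioxane–PhMe, 4 Å MS, 50 °C
Reagents that add atoms: none
Why: Proposed new method: an isoflavone-reductase mimic in which the chiral phosphoric acid hydrogen-bonds/protonates the chromone carbonyl (4-hydroxybenzopyrylium character), the Hantzsch ester transfers hydride to C2, and the resulting 2H-chromen-4-ol is tautomerised inside the chiral phosphate pocket by enantioselective protonation at C3, setting (3R) in the last step with no base present to racemise it and with alkenes, phenols and the product ketone inert to the reductant; the closest known reaction type is the chiral-phosphoric-acid/Hantzsch-ester transfer hydrogenation of 3-substituted quinolines (1,4-hydride addition, then enantio-determining Brønsted-acid protonation) and the Hantzsch-ester reduction of benzopyrylium ions; the facial sense of TRIP on this substrate is not established and is checked by chiral HPLC/CD on the first run.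

## Compound list

1 | 4-hydroxy-2,6-dimethoxybenzaldehyde | O=Cc1c(OC)cc(O)cc1OC | starting material
2 | 3,5-dimethoxy-4-methylphenol | Cc1c(OC)cc(O)cc1OC | intermediate
3 | 1-(6-hydroxy-2,4-dimethoxy-3-methylphenyl)ethan-1-one | CC(=O)c1c(O)cc(OC)c(C)c1OC | intermediate
4 | 5-bromo-2,4-dimethoxybenzaldehyde | O=Cc1cc(Br)c(OC)cc1OC | starting material
5 | (E)-3-(5-bromo-2,4-dimethoxyphenyl)-1-(6-hydroxy-2,4-dimethoxy-3-methylphenyl)prop-2-en-1-one | O=C(/C=C/c1cc(Br)c(OC)cc1OC)c1c(O)cc(OC)c(C)c1OC | intermediate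
6 | (±)-2-(5-bromo-2,4-dimethoxyphenyl)-5,7-dimethoxy-6-methylchroman-4-one | COc1cc(OC)c(C2CC(=O)c3c(OC)c(C)c(OC)cc3O2)cc1Br | intermediate
7 | 3-(5-bromo-2,4-dimethoxyphenyl)-5,7-dimethoxy-6-methyl-4H-chromen-4-one | COc1cc(OC)c(-c2coc3cc(OC)c(C)c(OC)c3c2=O)cc1Br | intermediate
8 | 3-(5-bromo-2,4-dihydroxyphenyl)-5,7-dihydroxy-6-methyl-4H-chromen-4-one | Oc1cc(O)c(-c2coc3cc(O)c(C)c(O)c3c2=O)cc1Br | intermediate
9 | 3-(2,4-diacetoxy-5-bromophenyl)-6-methyl-4-oxo-4H-chromene-5,7-diyl diacetate | CC(=O)Oc1cc(OC(C)=O)c(-c2coc3cc(OC(C)=O)c(C)c(OC(C)=O)c3c2=O)cc1Br | intermediate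
10 | 3-[2,4-diacetoxy-5-(tributylstannyl)phenyl]-6-methyl-4-oxo-4H-chromene-5,7-diyl diacetate | CC(=O)Oc1cc(OC(C)=O)c(-c2coc3cc(OC(C)=O)c(C)c(OC(C)=O)c3c2=O)cc1[Sn](CCCC)(CCCC)CCCC | intermediate
11 | geranyl bromide, (2E)-1-bromo-3,7-dimethylocta-2,6-diene | CC(C)=CCC/C(C)=C/CBr | starting material
12 | 3-{2,4-diacetoxy-5-[(2E)-3,7-dimethylocta-2,6-dien-1-yl]phenyl}-6-methyl-4-oxo-4H-chromene-5,7-diyl diacetate | CC(C)=CCC/C(C)=C/Cc1cc(-c2coc3cc(OC(C)=O)c(C)c(OC(C)=O)c3c2=O)c(OC(C)=O)cc1OC(C)=O | intermediate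
13 | 3-{5-[(2E)-3,7-dimethylocta-2,6-dien-1-yl]-2,4-dihydroxyphenyl}-5,7-dihydroxy-6-methyl-4H-chromen-4-one | CC(C)=CCC/C(C)=C/Cc1cc(-c2coc3cc(O)c(C)c(O)c3c2=O)c(O)cc1O | intermediate
14 | (3R)-3-{5-[(2E)-3,7-dimethylocta-2,6-dien-1-yl]-2,4-dihydroxyphenyl}-5,7-dihydroxy-6-methylchroman-4-one | CC(C)=CCC/C(C)=C/Cc1cc([C@@H]2COc3cc(O)c(C)c(O)c3C2=O)c(O)cc1O | target

## Step count and risks

Total step count: 9. Longest linear sequence: 9 (1 → 2 → 3 → 6 → 7 → 9 → 10 → 12 → 13 → 14); 4 and 11 are bought.

The three steps most likely to fail: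

**Step 9 (new enantioselective transfer hydrogenation).** The chromone may be too weakly electrophilic for the phosphoric acid/Hantzsch ester pair, or the enol may tautomerise outside the chiral pocket and give low ee. The fallback replaces enantioselective protonation by a dynamic kinetic resolution and sets out from 13. All four phenols are silylated (TBSOTf, 2,6-lutidine, CH2Cl2) to the tetrakis(tert-butyldimethylsilyl) ether of isoflavone 13, F3. Noyori–Ikariya transfer hydrogenation (RuCl[(R,R)-TsDPEN](p-cymene), HCO2H/Et3N, EtOAc, 40 °C) reduces C2=C3 and then the ketone of the rapidly racemising isoflavanone, giving the (3R,4R)-cis-isoflavan-4-ol tetrakis-TBS ether F4. Dess–Martin oxidation (CH2Cl2, 0 °C) returns the ketone without touching C3, giving the (3R)-isoflavanone tetrakis-TBS ether F5. HF·pyridine (THF, 0 °C) removes the silyl groups under acidic conditions and the route is rejoined at 14.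

**Step 4 (iodine(III) aryl shift on the flavanone).** Flavone formation, attack of the reagent on the electron-rich rings, or acid-induced reopening to the chalcone may compete. The fallback sets out from chalcone 5, isolated by working up step 3 before the acid reflux. Thallium(III) nitrate trihydrate in MeOH/HC(OMe)3 at rt rearranges the open-chain enone (the classical oxidative chalcone rearrangement) to 2-(5-bromo-2,4-dimethoxyphenyl)-1-(6-hydroxy-2,4-dimethoxy-3-methylphenyl)-3,3-dimethoxypropan-1-one F1. Refluxing HCl/MeOH then closes the pyranone through the free phenol with loss of methanol, and the route is rejoined at 7.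

**Step 6 (stannylation of the hindered, oxygen-rich aryl bromide).** Slow oxidative addition or homocoupling may limit the yield. The fallback changes the aryl nucleophile from tin to boron and sets out from 9. Miyaura borylation (B2pin2, Pd(dppf)Cl2, KOAc, dioxane, 85 °C) gives 3-[2,4-diacetoxy-5-(4,4,5,5-tetramethyl-1,3,2-dioxaborolan-2-yl)phenyl]-6-methyl-4-oxo-4H-chromene-5,7-diyl diacetate F2. Suzuki–Miyaura allylation of F2 with geranyl bromide 11 (Pd(PPh3)4, anhydrous K3PO4, THF, 60 °C) again goes through the geometry-retaining η3-geranyl-palladium complex, and the route is rejoined at 12.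

## Further compounds

F1 | step 4 | 2-(5-bromo-2,4-dimethoxyphenyl)-1-(6-hydroxy-2,4-dimethoxy-3-methylphenyl)-3,3-dimethoxypropan-1-one (racemic) | COC(OC)C(C(=O)c1c(O)cc(OC)c(C)c1OC)c1cc(Br)c(OC)cc1OC
F2 | step 6 | 3-[2,4-diacetoxy-5-(4,4,5,5-tetramethyl-1,3,2-dioxaborolan-2-yl)phenyl]-6-methyl-4-oxo-4H-chromene-5,7-diyl diacetate | CC(=O)Oc1cc(OC(C)=O)c(-c2coc3cc(OC(C)=O)c(C)c(OC(C)=O)c3c2=O)cc1B1OC(C)(C)C(C)(C)O1
F3 | step 9 | 3-{5-[(2E)-3,7-dimethylocta-2,6-dien-1-yl]-2,4-bis(tert-butyldimethylsilyloxy)phenyl}-5,7-bis(tert-butyldimethylsilyloxy)-6-methyl-4H-chromen-4-one | CC(C)=CCC/C(C)=C/Cc1cc(-c2coc3cc(O[Si](C)(C)C(C)(C)C)c(C)c(O[Si](C)(C)C(C)(C)C)c3c2=O)c(O[Si](C)(C)C(C)(C)C)cc1O[Si](C)(C)C(C)(C)C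
F4 | step 9 | (3R,4R)-3-{5-[(2E)-3,7-dimethylocta-2,6-dien-1-yl]-2,4-bis(tert-butyldimethylsilyloxy)phenyl}-5,7-bis(tert-butyldimethylsilyloxy)-6-methylchroman-4-ol (cis) | CC(C)=CCC/C(C)=C/Cc1cc([C@@H]2COc3cc(O[Si](C)(C)C(C)(C)C)c(C)c(O[Si](C)(C)C(C)(C)C)c3[C@@H]2O)c(O[Si](C)(C)C(C)(C)C)cc1O[Si](C)(C)C(C)(C)C
F5 | step 9 | (3R)-3-{5-[(2E)-3,7-dimethylocta-2,6-dien-1-yl]-2,4-bis(tert-butyldimethylsilyloxy)phenyl}-5,7-bis(tert-butyldimethylsilyloxy)-6-methylchroman-4-one | CC(C)=CCC/C(C)=C/Cc1cc([C@@H]2COc3cc(O[Si](C)(C)C(C)(C)C)c(C)c(O[Si](C)(C)C(C)(C)C)c3C2=O)c(O[Si](C)(C)C(C)(C)C)cc1O[Si](C)(C)C(C)(C)C
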